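**Retrosynthetic overview**
1. Target 12 ⇒ tris-silyl ether 11 by global desilylation; the aliphatic acetate is the only ester present.
2. 11 ⇒ terminal alkene 9 + silyloxystyrene 10 by E-selective cross-metathesis (C6=C7).
3. 9 ⇒ allylic acetate 6 + vinyl bromide 7 by hydroboration/B-alkyl Suzuki coupling (C5–C6).
4. 6 ⇒ 5-aryl-1-pentene 5 + AcOH: the C3–O bond and the only stereocentre are made together by a catalytic enantioselective branched allylic C–H acetoxylation (key step).
5. 5 ⇒ silylated 4-bromocatechol 2 + 5-bromopentene 3 (Negishi); no ring is formed, both arenes are bought.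

Assumptions: the SMILES is read as the (3R,6E) isomer; tert-butyldimethyl(4-vinylphenoxy)silane is taken as a catalogue monomer; for the new catalyst in step 3 the ligand antipode that gives (S)-6 is fixed by a pilot run (Mosher analysis of the derived alcohol).

**Step 1**
Reactants: 1 4-bromobenzene-1,2-diol
Product: 2 4-bromo-1,2-bis(tert-butyldimethylsilyloxy)benzene
Conditions: TBSCl (2.4 equiv), imidazole (5 equiv), DMF, 0 °C → rt, 12 h
Reagents that add atoms: tert-butyldimethylsilyl chloride (TBSCl), CC(C)(C)[Si](C)(C)Cl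
Why: Imidazole-promoted O-silylation (substitution at silicon) of both phenols masks the acidic, oxidisable, metal-chelating catechol for the organometallic and oxidative steps; no stereocentre is involved.

**Step 2**
Reactants: 2 4-bromo-1,2-bis(tert-butyldimethylsilyloxy)benzene; 3 5-bromopent-1-ene
Product: 5 4-(pent-4-en-1-yl)-1,2-bis(tert-butyldimethylsilyloxy)benzene, via pent-4-en-1-ylzinc bromide 4 (not isolated)
Conditions: 3 (1.5 equiv), Zn dust (2.2 equiv), I2 (5 mol%), DMA, 80 °C, 3 h; then 2, Pd(OAc)2 (2 mol%), SPhos (4 mol%), THF, 50 °C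
Reagents that add atoms: zinc, [Zn] (stays only in intermediate 4)
Why: Zinc insertion into the primary bromide followed by base-free Negishi cross-coupling joins the sp3 chain to the aryl bromide, and a primary alkylzinc leaves the aryl silyl ethers and the terminal alkene alone; no stereocentre is formed.

**Step 3**
Reactants: 5 4-(pent-4-en-1-yl)-1,2-bis(tert-butyldimethylsilyloxy)benzene
Product: 6 (S)-5-[3,4-bis(tert-butyldimethylsilyloxy)phenyl]pent-1-en-3-yl acetate
Conditions: Pd(OAc)2 (10 mol%), L* (12 mol%; new sulfoxide–oxazoline ligand, the like diastereomer of 4-tert-butyl-2-[2-(mesitylsulfinyl)phenyl]-4,5-dihydrooxazole; enantiomer chosen for the (S)-acetate), 2,5-dimethyl-1,4-benzoquinone (1.5 equiv), AcOH (6 equiv), 1,4-dioxane, 45 °C, 48 h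
Reagents that add atoms: acetic acid, CC(=O)O
Why: Proposed new method: enantioselective, branch-selective intermolecular allylic C–H acetoxylation of an unactivated terminal alkene. The sulfoxide arm of L* assists acetate-mediated allylic C–H cleavage at Pd(II) (only the terminal olefin binds, so benzylic C–H bonds and the arene are spared) to give a cationic (L*)Pd(π-allyl) that equilibrates by η3–η1–η3 faster than it is trapped (Curtin–Hammett). The Pd-bound acetate is then delivered inner-sphere through a seven-membered SE2′-type (3,3′-like) reductive elimination from the terminal σ-allyl onto the internal carbon, so the C3–O bond and the (S) configuration are set together while the ligand is still on the metal, and the quinone reoxidises Pd(0) before it can re-ionise the product. The closest known reactions are the racemic Pd(II)/bis-sulfoxide/benzoquinone branched allylic C–H esterification of α-olefins and the Pd/sulfoxide–oxazoline asymmetric intramolecular allylic C–H oxidation; no catalyst yet gives high ee in the intermolecular branched case.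

**Step 4**
Reactants: 6 (S)-5-[3,4-bis(tert-butyldimethylsilyloxy)phenyl]pent-1-en-3-yl acetate; 7 vinyl bromide
Product: 9 (R)-1-[3,4-bis(tert-butyldimethylsilyloxy)phenyl]hept-6-en-3-yl acetate, via B-alkyl-9-BBN adduct 8 (not isolated)
Conditions: 9-BBN (0.5 M in THF, 1.3 equiv), THF, 0 °C → rt, 4 h; then 7 (1 M in THF, 3 equiv), PdCl2(dppf) (5 mol%), 3 M aq K3PO4 (3 equiv), THF, rt, 16 h
Reagents that add atoms: 9-BBN, B1C2CCCC1CCC2 (its boron and ring stay only in intermediate 8; one H remains in 9)
Why: Anti-Markovnikov hydroboration puts boron on the terminal carbon (γ to the acetate, so no β-elimination) and B-alkyl Suzuki–Miyaura coupling forms C5–C6; once hydroborated the acetate is no longer allylic, so Pd(0) cannot ionise it and C3 is carried through unchanged (S → R is only a swap of CIP priorities).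

**Step 5**
Reactants: 9 (R)-1-[3,4-bis(tert-butyldimethylsilyloxy)phenyl]hept-6-en-3-yl acetate; 10 tert-butyldimethyl(4-vinylphenoxy)silane
Product: 11 (3R,6E)-1-[3,4-bis(tert-butyldimethylsilyloxy)phenyl]-7-[4-(tert-butyldimethylsilyloxy)phenyl]hept-6-en-3-yl acetate
Conditions: 10 (3 equiv), Hoveyda–Grubbs II (5 mol%), CH2Cl2, 40 °C, 12 h, N2 sweep
Reagents that add atoms: none
Why: Olefin cross-metathesis of the only chain alkene with the styrene gives the conjugated β-alkylstyrene with high E selectivity under thermodynamic control, driven by ethylene loss; the remote stereocentre is untouched.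

**Step 6**
Reactants: 11 (3R,6E)-1-[3,4-bis(tert-butyldimethylsilyloxy)phenyl]-7-[4-(tert-butyldimethylsilyloxy)phenyl]hept-6-en-3-yl acetate
Product: 12 (3R,6E)-1-(3,4-dihydroxyphenyl)-7-(4-hydroxyphenyl)hept-6-en-3-yl acetate
Conditions: TBAF (1 M in THF, 3.6 equiv), AcOH (4 equiv), THF, 0 °C → rt, 2 h, Ar
Reagents that add atoms: none
Why: Fluoride-induced desilylation cleaves the three aryl silyl ethers, while the acetic acid buffer keeps the medium non-basic so the secondary alkyl acetate is neither solvolysed nor transferred and the catechol is not oxidised; no bond at C3 is touched.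

**Compound list**
1 | 4-bromobenzene-1,2-diol (4-bromocatechol) | Oc1ccc(Br)cc1O | starting material
2 | 4-bromo-1,2-bis(tert-butyldimethylsilyloxy)benzene | CC(C)(C)[Si](C)(C)Oc1ccc(Br)cc1O[Si](C)(C)C(C)(C)C | intermediate
3 | 5-bromopent-1-ene | C=CCCCBr | starting material
4 | pent-4-en-1-ylzinc bromide | C=CCCC[Zn]Br | intermediate
5 | 4-(pent-4-en-1-yl)-1,2-bis(tert-butyldimethylsilyloxy)benzene | C=CCCCc1ccc(O[Si](C)(C)C(C)(C)C)c(O[Si](C)(C)C(C)(C)C)c1 | intermediate
6 | (S)-5-[3,4-bis(tert-butyldimethylsilyloxy)phenyl]pent-1-en-3-yl acetate | CC(=O)O[C@H](C=C)CCc1ccc(O[Si](C)(C)C(C)(C)C)c(O[Si](C)(C)C(C)(C)C)c1 | intermediate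
7 | vinyl bromide (bromoethene) | C=CBr | starting material
8 | (R)-1-(9-borabicyclo[3.3.1]nonan-9-yl)-5-[3,4-bis(tert-butyldimethylsilyloxy)phenyl]pentan-3-yl acetate | CC(=O)O[C@H](CCB1C2CCCC1CCC2)CCc1ccc(O[Si](C)(C)C(C)(C)C)c(O[Si](C)(C)C(C)(C)C)c1 | intermediate
9 | (R)-1-[3,4-bis(tert-butyldimethylsilyloxy)phenyl]hept-6-en-3-yl acetate | CC(=O)O[C@H](CCC=C)CCc1ccc(O[Si](C)(C)C(C)(C)C)c(O[Si](C)(C)C(C)(C)C)c1 | intermediate
10 | tert-butyldimethyl(4-vinylphenoxy)silane | C=Cc1ccc(O[Si](C)(C)C(C)(C)C)cc1 | starting material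
11 | (3R,6E)-1-[3,4-bis(tert-butyldimethylsilyloxy)phenyl]-7-[4-(tert-butyldimethylsilyloxy)phenyl]hept-6-en-3-yl acetate | CC(=O)O[C@H](CC/C=C/c1ccc(O[Si](C)(C)C(C)(C)C)cc1)CCc1ccc(O[Si](C)(C)C(C)(C)C)c(O[Si](C)(C)C(C)(C)C)c1 | intermediate
12 | (3R,6E)-1-(3,4-dihydroxyphenyl)-7-(4-hydroxyphenyl)hept-6-en-3-yl acetate | CC(=O)O[C@H](CC/C=C/c1ccc(O)cc1)CCc1ccc(O)c(O)c1 | target

**Totals**
Total steps: 6. Longest linear sequence: 6 (1 → 12, fully linear).

**Three steps most likely to fail**

Step 3 (new catalyst; risks are low ee, linear acetate from outer-sphere attack, slow turnover). The fallback is known chemistry and replaces asymmetric catalysis by a resolution. It sets out from 5 and comes back at 6. The established racemic branched allylic C–H acetoxylation (Pd(OAc)2/1,2-bis(phenylsulfinyl)ethane 10 mol%, benzoquinone, AcOH, dioxane, 43 °C) gives racemic 5-[3,4-bis(tert-butyldimethylsilyloxy)phenyl]pent-1-en-3-yl acetate F1. Immobilised Candida antarctica lipase B with n-butanol in MTBE at 30 °C transesterifies only the (S)-acetate (vinyl in the medium pocket, arylethyl in the large one) to (S)-5-[3,4-bis(tert-butyldimethylsilyloxy)phenyl]pent-1-en-3-ol F2 and leaves (R)-5-[3,4-bis(tert-butyldimethylsilyloxy)phenyl]pent-1-en-3-yl acetate F3 behind. F2 is separated on silica and acetylated (Ac2O, pyridine, DMAP, 0 °C) to 6. This costs two extra steps and at most half of the material.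

Step 4 (risks are partial loss of the acetate or aryl silyl ethers in aqueous base and sluggish transmetallation). The fallback replaces the borane/base coupling by a base-free organozinc coupling. It sets out from 6 and comes back at 9. Hydroboration as before gives 8, and oxidation with H2O2 in pH 7 phosphate buffer at 0 °C (kept neutral to prevent 1,3-acetyl migration) gives (S)-5-[3,4-bis(tert-butyldimethylsilyloxy)phenyl]-1-hydroxypentan-3-yl acetate F4. Appel iodination (I2, PPh3, imidazole, CH2Cl2, 0 °C) gives (S)-5-[3,4-bis(tert-butyldimethylsilyloxy)phenyl]-1-iodopentan-3-yl acetate F5. Zinc insertion (Zn dust, LiCl, THF, 40 °C) gives {(S)-3-acetoxy-5-[3,4-bis(tert-butyldimethylsilyloxy)phenyl]pentyl}zinc iodide F6, not isolated, which undergoes Negishi coupling with vinyl bromide 7 (Pd(PPh3)4, THF, rt) to 9.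

Step 5 (risks are styrene homodimerisation consuming catalyst, incomplete conversion, and Ru–H alkene migration). The fallback forms the aryl–vinyl bond by Mizoroki–Heck arylation instead of metathesis. It sets out from 9 and comes back at 11. Compound 9 is arylated with purchased tert-butyl(4-iodophenoxy)dimethylsilane (CC(C)(C)[Si](C)(C)Oc1ccc(I)cc1) under ligand-free phase-transfer conditions (Pd(OAc)2, Bu4NCl, NaHCO3, DMF, 50 °C). Syn-insertion and syn-β-hydride elimination give the (E)-styrene 11 directly; the minor allyl-arene isomer is removed on AgNO3-silica. No new intermediate is made.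

**Further compounds**
F1 | step 3 | rac-5-[3,4-bis(tert-butyldimethylsilyloxy)phenyl]pent-1-en-3-yl acetate | CC(=O)OC(C=C)CCc1ccc(O[Si](C)(C)C(C)(C)C)c(O[Si](C)(C)C(C)(C)C)c1
F2 | step 3 | (S)-5-[3,4-bis(tert-butyldimethylsilyloxy)phenyl]pent-1-en-3-ol | O[C@H](C=C)CCc1ccc(O[Si](C)(C)C(C)(C)C)c(O[Si](C)(C)C(C)(C)C)c1
F3 | step 3 | (R)-5-[3,4-bis(tert-butyldimethylsilyloxy)phenyl]pent-1-en-3-yl acetate | CC(=O)O[C@@H](C=C)CCc1ccc(O[Si](C)(C)C(C)(C)C)c(O[Si](C)(C)C(C)(C)C)c1
F4 | step 4 | (S)-5-[3,4-bis(tert-butyldimethylsilyloxy)phenyl]-1-hydroxypentan-3-yl acetate | CC(=O)O[C@H](CCO)CCc1ccc(O[Si](C)(C)C(C)(C)C)c(O[Si](C)(C)C(C)(C)C)c1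
F5 | step 4 | (S)-5-[3,4-bis(tert-butyldimethylsilyloxy)phenyl]-1-iodopentan-3-yl acetate | CC(=O)O[C@H](CCI)CCc1ccc(O[Si](C)(C)C(C)(C)C)c(O[Si](C)(C)C(C)(C)C)c1
F6 | step 4 | {(S)-3-acetoxy-5-[3,4-bis(tert-butyldimethylsilyloxy)phenyl]pentyl}zinc iodide | CC(=O)O[C@H](CC[Zn]I)CCc1ccc(O[Si](C)(C)C(C)(C)C)c(O[Si](C)(C)C(C)(C)C)c1
F0 | step 5 | none | none
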